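Numbering (2-oxaspiro[4.5]decane): C1 bears the side chain C1′(OAr′)–C2′H2OH, then O2, C3 (aryl), C4 (CH2OH), C5 (spiro), C6=C7(OMe)–C8(=O)–C9=C10.
Retrosynthesis: remove the silyl groups and the C9=C10 unsaturation, and return C3 to its kinetic epimer. Then cut C5–C10 and C6=C7 (Robinson spiroannulation) back to a C5-formyl tetrahydrofuran, and cut C3–C4 and C5–C1 together (Prins–pinacol cascade) back to a 2-aryl-4-(Z-alkenyl)-1,3-dioxolane. Finally cut C1′–OAr′ (Mitsunobu), the Z-alkene (Wittig, cross-metathesis) and the acetal, which leads to D-ribose, vanillin, dihydroconiferyl alcohol and cis-butenediol.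
Enabling feature: C1, C1′ and C2′ carry three contiguous oxygens (ribose C3, C4, C5), and O2 on C1 is bonded to the benzylic carbon C3, which is an aryl acetal carbon. C5 and C6 are ribose C1 and C2, so a 1,2-shift of ribose C3 from C2 to C1 closes the ring O2–C3–C4–C5–C1 and frees C6 as a formyl group.
Forward order: acyclic ribose-derived dioxolane (steps 1–9), tetrahydrofuran ring (step 10), cyclohexenone ring (step 11), C3 inversion (step 12), dienone (step 13), deprotection (step 14).
Stereochemistry: C1 is ribose C3, retained in the shift. C1′ is ribose C4, inverted by Mitsunobu. C4 comes from the Z-alkene in a chair Prins transition state. C5 comes from Michael addition anti to the C4 and C1 substituents. C3 is set by benzylic equilibration (aryl trans to C4–CH2OR).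

Key step: step 10

Remark: Ar = 3-methoxy-4-(triisopropylsilyloxy)phenyl; Ar′ = 2-methoxy-4-[3-(tert-butyldimethylsilyloxy)propyl]phenyl; TIPS, TBS and TBDPS are the usual silyl groups. Compounds 5–13 are mixtures at the acetal carbon (5 and 6 also at the anomeric carbon) and 14 is a mixture at C5. These converge in steps 5, 10 and 11, so the SMILES leave those centres open.
Assumption: 1-methoxybut-3-en-2-one (15) and the ruthenium catalyst of step 9 are purchased.

Step 1
Reactants: 1 vanillin
Product: 2 3-methoxy-4-(triisopropylsilyloxy)benzaldehyde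
Conditions: iPr3SiCl, imidazole, DMF, 0 °C → rt
Reagents that add atoms: triisopropylsilyl chloride, CC(C)[Si](Cl)(C(C)C)C(C)C
Why: Imidazole-promoted silylation of the phenol; the bulky aryl TIPS ether is chosen because it should survive the ylide of step 5 while keeping the ring electron-rich enough for the benzylic equilibration of step 12.

Step 2
Reactants: 2 3-methoxy-4-(triisopropylsilyloxy)benzaldehyde
Product: 3 3-methoxy-4-(triisopropylsilyloxy)benzaldehyde dimethyl acetal
Conditions: HC(OMe)3, p-TsOH·H2O (cat.), CH2Cl2, rt; Et3N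
Reagents that add atoms: trimethyl orthoformate, COC(OC)OC
Why: Acid-catalysed acetalisation driven by the orthoester (methyl formate leaves) gives the acetal donor needed for transacetalisation onto the sugar.

Step 3
Reactants: 4 D-ribose; 3 3-methoxy-4-(triisopropylsilyloxy)benzaldehyde dimethyl acetal
Product: 5 2,3-O-(Ar-methylidene)-D-ribofuranose (anomers and acetal epimers)
Conditions: CSA (cat.), DMF, 45 °C, reduced pressure; Et3N
Reagents that add atoms: none
Why: Transacetalisation onto the cis-2,3-diol of the furanose form gives the cis-fused bicyclic acetal, as in acetonide or benzylidene formation on ribose, with methanol stripped off to drive the equilibrium; the ribose stereocentres are untouched.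

Step 4
Reactants: 5 2,3-O-(Ar-methylidene)-D-ribofuranose
Product: 6 5-O-TBDPS-2,3-O-(Ar-methylidene)-D-ribofuranose
Conditions: t-BuPh2SiCl (1.05 equiv), imidazole, DMF, 0 °C
Reagents that add atoms: tert-butyldiphenylsilyl chloride, CC(C)(C)[Si](Cl)(c1ccccc1)c1ccccc1
Why: Selective silylation of the primary hydroxyl over the hemiacetal hydroxyl with a bulky silyl chloride; TBDPS is used because it should not migrate to the neighbouring alkoxide under the basic conditions of step 5.

Step 5
Reactants: 6 5-O-TBDPS-2,3-O-(Ar-methylidene)-D-ribofuranose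
Product: 7 1,2-dideoxy-3,4-O-(Ar-methylidene)-6-O-TBDPS-D-ribo-hex-1-enitol (free (5R)-hydroxyl)
Conditions: Ph3PCH3Br, KOtBu, THF, 0 °C → rt
Reagents that add atoms: methyltriphenylphosphonium bromide, C[P+](c1ccccc1)(c1ccccc1)c1ccccc1.[Br-]
Why: Wittig methylenation of the hydroxy aldehyde in equilibrium with the lactol, the standard opening of 2,3-O-alkylidene ribofuranoses, frees the ribose C4 hydroxyl and leaves the three stereocentres intact.

Step 6
Reactants: 8 dihydroconiferyl alcohol
Product: 9 4-[3-(tert-butyldimethylsilyloxy)propyl]-2-methoxyphenol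
Conditions: t-BuMe2SiCl (1.05 equiv), imidazole, CH2Cl2, 0 °C
Reagents that add atoms: tert-butyldimethylsilyl chloride, CC(C)(C)[Si](C)(C)Cl
Why: Chemoselective silylation of the primary aliphatic hydroxyl, which is more nucleophilic than the hydrogen-bonded guaiacol hydroxyl when one equivalent of silyl chloride is used at low temperature.

Step 7
Reactants: 7 1,2-dideoxy-3,4-O-(Ar-methylidene)-6-O-TBDPS-D-ribo-hex-1-enitol; 9 4-[3-(tert-butyldimethylsilyloxy)propyl]-2-methoxyphenol
Product: 10 1,2-dideoxy-3,4-O-(Ar-methylidene)-5-O-Ar′-6-O-TBDPS-L-lyxo-hex-1-enitol ((5S)-aryl ether)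
Conditions: PPh3, DIAD, toluene, 0 °C → rt
Reagents that add atoms: none
Why: Mitsunobu etherification, in which the phenol (pKa about 10) protonates the betaine and displaces the oxyphosphonium ion by SN2 with inversion, turning the (R)-carbinol of ribose C4 into the (S)-aryl ether that becomes C1′.

Step 8
Reactants: 11 (Z)-but-2-ene-1,4-diol
Product: 12 (Z)-1,4-bis(tert-butyldimethylsilyloxy)but-2-ene
Conditions: t-BuMe2SiCl (2.2 equiv), imidazole, DMF, rt
Reagents that add atoms: tert-butyldimethylsilyl chloride, CC(C)(C)[Si](C)(C)Cl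
Why: Routine bis-silylation of a primary diol gives the symmetrical Z cross-metathesis partner.

Step 9
Reactants: 10 1,2-dideoxy-3,4-O-(Ar-methylidene)-5-O-Ar′-6-O-TBDPS-L-lyxo-hex-1-enitol; 12 (Z)-1,4-bis(tert-butyldimethylsilyloxy)but-2-ene
Product: 13 2-Ar-4-[(Z)-3-(TBS-oxy)prop-1-enyl]-5-[(1S)-1-(Ar′-oxy)-2-(TBDPS-oxy)ethyl]-1,3-dioxolane (cis-4,5 with ribose C2/C3 configuration; acetal epimers)
Conditions: 12 (4 equiv), Ru(NO3)(=CH-C6H4-2-OiPr)[C,C′-chelating 1-(adamantyl)-3-(2,6-iPr2C6H3)imidazolin-2-ylidene] (7.5 mol%), THF, 35 °C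
Reagents that add atoms: none
Why: Z-selective olefin cross-metathesis, in which the cyclometalated ruthenium carbene forms side-bound all-syn metallacyclobutanes, so catalyst control and the Z geometry of 12 both favour the Z-1,2-disubstituted alkene; the hindered allylic dioxolane is not expected to homodimerise.

Step 10
Reactants: 13 2-Ar-4-[(Z)-3-(TBS-oxy)prop-1-enyl]-5-[(1S)-1-(Ar′-oxy)-2-(TBDPS-oxy)ethyl]-1,3-dioxolane
Product: 14 C5-formyl tetrahydrofuran with the C1 side chain [(1S)-1-(Ar′-oxy)-2-(TBDPS-oxy)ethyl], the C3 aryl (Ar) and the C4 CH2OTBS all cis (C5 epimers)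
Conditions: SnCl4 (2 equiv), 2,6-di-tert-butyl-4-methylpyridine (0.5 equiv), CH2Cl2, −78 → −25 °C; Et3N, aq. NaHCO3
Reagents that add atoms: none
Why: SnCl4 ionises the acetal reversibly; the oxocarbenium ion on the ribose C3 oxygen (O2=C3, tin alkoxide left on the allylic carbon) is attacked by the distal carbon of the Z-alkene (C3–C4 bond) to give a tetrahydropyran-4-yl cation next to the tin alkoxide, and a pinacol 1,2-shift of the ribose C3 carbon from the carbinol carbon to the cationic carbon (C5–C1 bond) ends the cascade and releases the carbinol carbon as the formyl group. The closest known reaction is the Lewis-acid Prins–pinacol rearrangement of 4-alkenyl-1,3-dioxolanes to 3-acyltetrahydrofurans, run here to the aldehyde oxidation level. The first ring forms by a 6-endo-trig cation–olefin (Prins) closure through a chair, and the tetrahydrofuran ring O2–C3–C4–C5–C1 then arises by contraction of that six-membered ring rather than by C–O bond formation, the migrating ring bond lying nearly parallel to the empty p orbital. C1 keeps the ribose C3 configuration because the migrating carbon shifts with retention; C3 and C4 are set in the chair in which the aryl group, the C1 side chain and the tin alkoxide are equatorial and the CH2OTBS group of the Z-alkene is therefore axial, which places aryl, CH2OTBS and side chain on one face, while C5 remains an epimerisable mixture. The step needs ionisation at the allylic oxygen, which Curtin–Hammett funnelling should secure because the regioisomeric oxocarbenium ion has only a 5-endo path, and it needs a single chair, which the cis-dioxolane of ribose should secure because the carbinol hydrogen is then the only group syn-axial to the axial CH2OTBS (no A(1,3) strain) without the C1 side chain becoming axial. The modest nucleophilicity of the doubly allylically oxygenated alkene is offset by the long-lived aryl-stabilised oxocarbenium ion and the intramolecular six-membered closure, and the hindered pyridine keeps adventitious HCl away from the silyl ethers.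

Step 11
Reactants: 14 all-cis C5-formyl tetrahydrofuran; 15 1-methoxybut-3-en-2-one
Product: 18 3-epi spiro-enone (7-methoxy-2-oxaspiro[4.5]dec-6-en-8-one; C1 side chain, C3 aryl and C4 CH2OTBS all cis; C10 anti to them), via pyrrolidine enamine 16 (not isolated), via keto aldehyde 17 (not isolated)
Conditions: pyrrolidine, 4 Å MS, toluene, rt; then 15, 0 °C → rt; then AcOH, H2O (2 equiv), 45 °C
Reagents that add atoms: none
Why: Enamine Michael addition followed by amine/acid-mediated aldol condensation (Robinson spiroannulation of an α-branched aldehyde), in which the planar enamine erases the C5 mixture and the enone should add to the face opposite the C4, C1 and C3 substituents, placing C10 anti and the formyl carbon C6 syn to them as in the target; only the methoxy-bearing α-carbon of the ketone can close a six-membered ring onto the aldehyde.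

Step 12
Reactants: 18 3-epi spiro-enone
Product: 19 spiro-enone with the C3 aryl trans to C4–CH2OTBS (target configuration at C1, C3, C4, C5 and C1′)
Conditions: BF3·OEt2 (0.3 equiv), CH2Cl2, −20 → 0 °C; Et3N
Reagents that add atoms: none
Why: Lewis-acid benzylic epimerisation, in which reversible ionisation of the C3–O2 bond to the 4-silyloxybenzyl cation and reclosure should equilibrate C3 towards the isomer free of the cis-vicinal aryl/CH2OTBS interaction on the crowded face, while the quaternary C5 and the non-benzylic C1, C4 and C1′ cannot change.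

Step 13
Reactants: 19 spiro-enone with trans C3 aryl
Product: 21 fully silylated target (7-methoxy-2-oxaspiro[4.5]deca-6,9-dien-8-one), via trimethylsilyl dienol ether 20 (not isolated)
Conditions: LiN(SiMe3)2, Me3SiCl, THF, −78 °C; then Pd(OAc)2 (1.2 equiv), MeCN, rt
Reagents that add atoms: none
Why: Saegusa–Ito dehydrogenation, in which deprotonation can occur only at C9 because C5 is quaternary, and the silyl dienol ether is palladated by divalent palladium and loses the C10 hydrogen by β-hydride elimination to give the cross-conjugated dienone and zerovalent palladium.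

Step 14
Reactants: 21 fully silylated target
Product: 22 CNP0252711.1 (target)
Conditions: Bu4NF, AcOH (1:1, excess), THF, 0 °C → rt
Reagents that add atoms: none
Why: Fluoride-mediated global desilylation of the two TBS ethers, the TBDPS ether and the aryl TIPS ether, buffered with acetic acid so that no alkoxide or phenoxide is present to add to the dienone or open the benzylic ether.

Compound list
1 | vanillin | COc1cc(C=O)ccc1O | starting material
2 | 3-methoxy-4-(triisopropylsilyloxy)benzaldehyde | COc1cc(C=O)ccc1O[Si](C(C)C)(C(C)C)C(C)C | intermediate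
3 | 3-methoxy-4-(triisopropylsilyloxy)benzaldehyde dimethyl acetal | COc1cc(C(OC)OC)ccc1O[Si](C(C)C)(C(C)C)C(C)C | intermediate
4 | D-ribose | O=C[C@H](O)[C@H](O)[C@H](O)CO | starting material
5 | 2,3-O-(Ar-methylidene)-D-ribofuranose (anomers, acetal epimers) | OC[C@H]1OC(O)[C@@H]2OC(c3ccc(O[Si](C(C)C)(C(C)C)C(C)C)c(OC)c3)O[C@H]12 | intermediate
6 | 5-O-TBDPS-2,3-O-(Ar-methylidene)-D-ribofuranose | CC(C)(C)[Si](c1ccccc1)(c1ccccc1)OC[C@H]1OC(O)[C@@H]2OC(c3ccc(O[Si](C(C)C)(C(C)C)C(C)C)c(OC)c3)O[C@H]12 | intermediate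
7 | 1,2-dideoxy-3,4-O-(Ar-methylidene)-6-O-TBDPS-D-ribo-hex-1-enitol | C=C[C@@H]1OC(c2ccc(O[Si](C(C)C)(C(C)C)C(C)C)c(OC)c2)O[C@@H]1[C@H](O)CO[Si](c2ccccc2)(c2ccccc2)C(C)(C)C | intermediate
8 | dihydroconiferyl alcohol | COc1cc(CCCO)ccc1O | starting material
9 | 4-[3-(tert-butyldimethylsilyloxy)propyl]-2-methoxyphenol | COc1cc(CCCO[Si](C)(C)C(C)(C)C)ccc1O | intermediate
10 | 1,2-dideoxy-3,4-O-(Ar-methylidene)-5-O-Ar′-6-O-TBDPS-L-lyxo-hex-1-enitol | C=C[C@@H]1OC(c2ccc(O[Si](C(C)C)(C(C)C)C(C)C)c(OC)c2)O[C@@H]1[C@H](CO[Si](c2ccccc2)(c2ccccc2)C(C)(C)C)Oc2ccc(CCCO[Si](C)(C)C(C)(C)C)cc2OC | intermediate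
11 | (Z)-but-2-ene-1,4-diol | OC/C=C\CO | starting material
12 | (Z)-1,4-bis(tert-butyldimethylsilyloxy)but-2-ene | CC(C)(C)[Si](C)(C)OC/C=C\CO[Si](C)(C)C(C)(C)C | intermediate
13 | 2-Ar-4-[(Z)-3-(TBS-oxy)prop-1-enyl]-5-[(1S)-1-(Ar′-oxy)-2-(TBDPS-oxy)ethyl]-1,3-dioxolane (key-step precursor) | CC(C)(C)[Si](C)(C)OC/C=C\[C@@H]1OC(c2ccc(O[Si](C(C)C)(C(C)C)C(C)C)c(OC)c2)O[C@@H]1[C@H](CO[Si](c2ccccc2)(c2ccccc2)C(C)(C)C)Oc2ccc(CCCO[Si](C)(C)C(C)(C)C)cc2OC | intermediate
14 | all-cis C5-formyl tetrahydrofuran (key-step product, C5 epimers) | O=CC1[C@H](CO[Si](C)(C)C(C)(C)C)[C@H](c2ccc(O[Si](C(C)C)(C(C)C)C(C)C)c(OC)c2)O[C@@H]1[C@H](CO[Si](c2ccccc2)(c2ccccc2)C(C)(C)C)Oc2ccc(CCCO[Si](C)(C)C(C)(C)C)cc2OC | intermediate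
15 | 1-methoxybut-3-en-2-one | COCC(=O)C=C | starting material
16 | pyrrolidine enamine of 14 | C(=C1[C@H](CO[Si](C)(C)C(C)(C)C)[C@H](c2ccc(O[Si](C(C)C)(C(C)C)C(C)C)c(OC)c2)O[C@@H]1[C@H](CO[Si](c2ccccc2)(c2ccccc2)C(C)(C)C)Oc2ccc(CCCO[Si](C)(C)C(C)(C)C)cc2OC)N1CCCC1 | intermediate
17 | keto aldehyde (C5 quaternary: formyl and 4-methoxy-3-oxobutyl) | O=C[C@]1(CCC(=O)COC)[C@H](CO[Si](C)(C)C(C)(C)C)[C@H](c2ccc(O[Si](C(C)C)(C(C)C)C(C)C)c(OC)c2)O[C@@H]1[C@H](CO[Si](c2ccccc2)(c2ccccc2)C(C)(C)C)Oc2ccc(CCCO[Si](C)(C)C(C)(C)C)cc2OC | intermediate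
18 | 3-epi spiro-enone (C3 aryl cis to C4–CH2OTBS) | COC1=C[C@]2(CCC1=O)[C@H](CO[Si](C)(C)C(C)(C)C)[C@H](c3ccc(O[Si](C(C)C)(C(C)C)C(C)C)c(OC)c3)O[C@@H]2[C@H](CO[Si](c3ccccc3)(c3ccccc3)C(C)(C)C)Oc3ccc(CCCO[Si](C)(C)C(C)(C)C)cc3OC | intermediate
19 | spiro-enone with C3 aryl trans to C4–CH2OTBS | COC1=C[C@]2(CCC1=O)[C@H](CO[Si](C)(C)C(C)(C)C)[C@@H](c3ccc(O[Si](C(C)C)(C(C)C)C(C)C)c(OC)c3)O[C@@H]2[C@H](CO[Si](c3ccccc3)(c3ccccc3)C(C)(C)C)Oc3ccc(CCCO[Si](C)(C)C(C)(C)C)cc3OC | intermediate
20 | trimethylsilyl dienol ether of 19 (C8–OTMS, C8=C9) | COC1=C[C@]2(CC=C1O[Si](C)(C)C)[C@H](CO[Si](C)(C)C(C)(C)C)[C@@H](c3ccc(O[Si](C(C)C)(C(C)C)C(C)C)c(OC)c3)O[C@@H]2[C@H](CO[Si](c3ccccc3)(c3ccccc3)C(C)(C)C)Oc3ccc(CCCO[Si](C)(C)C(C)(C)C)cc3OC | intermediate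
21 | fully silylated target (spiro-dienone) | COC1=C[C@]2(C=CC1=O)[C@H](CO[Si](C)(C)C(C)(C)C)[C@@H](c3ccc(O[Si](C(C)C)(C(C)C)C(C)C)c(OC)c3)O[C@@H]2[C@H](CO[Si](c3ccccc3)(c3ccccc3)C(C)(C)C)Oc3ccc(CCCO[Si](C)(C)C(C)(C)C)cc3OC | intermediate
22 | CNP0252711.1 | COC1=C[C@]2(C=CC1=O)[C@H](CO)[C@@H](c1ccc(O)c(OC)c1)O[C@@H]2[C@H](CO)Oc1ccc(CCCO)cc1OC | target

Total step count: 14. Longest linear sequence: 12 steps (vanillin to 22 through steps 1–5, 7 and 9–14); 10 steps from D-ribose.

Steps most likely to fail

Step 10. The alkene carries an oxygenated carbon on each side and is a weak nucleophile, so its attack on the well-stabilised aryl oxocarbenium ion may be slow. Halide capture or proton loss from the unstabilised secondary cation, silyl-ether cleavage, or a 2-oxonia-Cope/aldol course that erodes the C1 configuration could then outrun the 1,2-shift. Partial C3 epimerisation in the flask would be harmless, since step 12 converges both epimers. The fallback separates cyclisation from ring contraction. It sets out from 13: a bromide-terminated Prins cyclisation (SnBr4, CH2Cl2, −78 °C, aqueous work-up) should give the 4-bromotetrahydropyran-3-ol, bromohydrin F1, with bromide, hydroxyl, aryl and side chain equatorial. Treating it with AgBF4 and 2,6-di-tert-butylpyridine (CH2Cl2, 0 °C) should trigger the silver-assisted semipinacol ring contraction, the ring C–C bond antiperiplanar to the equatorial C–Br bond migrating. The route is rejoined at 14.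

Step 9. Initiation at the hindered allylic dioxolane carbon may be slow, and secondary metathesis may lower conversion or erode the Z geometry. The fallback builds the Z-alkene by carbonyl olefination and sets out from 10. Lemieux–Johnson cleavage (OsO4 cat., NaIO4, 2,6-lutidine, dioxane–H2O) gives the α-alkoxy aldehyde F2, which is used crude. Still–Gennari olefination (methyl bis(2,2,2-trifluoroethyl)phosphonoacetate, KN(SiMe3)2, 18-crown-6, THF, −78 °C) gives the methyl Z-enoate F3. Reduction with iBu2AlH (CH2Cl2, −78 °C) gives the Z-allylic alcohol F4, and silylation (t-BuMe2SiCl, imidazole) rejoins the route at 13.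

Step 11. Enamine formation and Michael addition at the aldehyde carbon, flanked by two cis substituents, may be sluggish. The alkoxy enone may polymerise or be consumed by aza-Michael addition, and the enamine may open the tetrahydrofuran by β-elimination. The fallback changes the nucleophile and moves the activation to the acceptor, and sets out from 14. Enol silylation (Me3SiOTf, Et3N, CH2Cl2, 0 °C) gives the isolable trimethylsilyl enol ether F5. A Mukaiyama–Michael addition to 15 (BF3·OEt2, iPrOH, CH2Cl2, −78 → −30 °C, hydrolytic work-up) under the same steric control rejoins the route at keto aldehyde 17, which is cyclised with pyrrolidinium acetate to 18 as in the last stage of step 11.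

Further compounds
F1 | step 10 | 4-bromo-6-Ar-5-(TBS-oxymethyl)-2-[(1S)-1-(Ar′-oxy)-2-(TBDPS-oxy)ethyl]tetrahydropyran-3-ol (bromohydrin; Br, OH, Ar and side chain equatorial, CH2OTBS axial) | Br[C@@H]1[C@H](CO[Si](C)(C)C(C)(C)C)[C@H](c2ccc(O[Si](C(C)C)(C(C)C)C(C)C)c(OC)c2)O[C@H]([C@H](CO[Si](c2ccccc2)(c2ccccc2)C(C)(C)C)Oc2ccc(CCCO[Si](C)(C)C(C)(C)C)cc2OC)[C@H]1O
F2 | step 9 | 2-Ar-5-[(1S)-1-(Ar′-oxy)-2-(TBDPS-oxy)ethyl]-1,3-dioxolane-4-carbaldehyde | O=C[C@@H]1OC(c2ccc(O[Si](C(C)C)(C(C)C)C(C)C)c(OC)c2)O[C@@H]1[C@H](CO[Si](c2ccccc2)(c2ccccc2)C(C)(C)C)Oc2ccc(CCCO[Si](C)(C)C(C)(C)C)cc2OC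
F3 | step 9 | methyl (Z)-3-{2-Ar-5-[(1S)-1-(Ar′-oxy)-2-(TBDPS-oxy)ethyl]-1,3-dioxolan-4-yl}acrylate | COC(=O)/C=C\[C@@H]1OC(c2ccc(O[Si](C(C)C)(C(C)C)C(C)C)c(OC)c2)O[C@@H]1[C@H](CO[Si](c2ccccc2)(c2ccccc2)C(C)(C)C)Oc2ccc(CCCO[Si](C)(C)C(C)(C)C)cc2OC
F4 | step 9 | (Z)-3-{2-Ar-5-[(1S)-1-(Ar′-oxy)-2-(TBDPS-oxy)ethyl]-1,3-dioxolan-4-yl}prop-2-en-1-ol | OC/C=C\[C@@H]1OC(c2ccc(O[Si](C(C)C)(C(C)C)C(C)C)c(OC)c2)O[C@@H]1[C@H](CO[Si](c2ccccc2)(c2ccccc2)C(C)(C)C)Oc2ccc(CCCO[Si](C)(C)C(C)(C)C)cc2OC
F5 | step 11 | trimethylsilyl enol ether of 14 | C[Si](C)(C)OC=C1[C@H](CO[Si](C)(C)C(C)(C)C)[C@H](c2ccc(O[Si](C(C)C)(C(C)C)C(C)C)c(OC)c2)O[C@@H]1[C@H](CO[Si](c2ccccc2)(c2ccccc2)C(C)(C)C)Oc2ccc(CCCO[Si](C)(C)C(C)(C)C)cc2OC
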